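**Retrosynthetic overview**
1. Target 18 ⇐ tris-silyl ether 17 (three aryl silyl ethers removed last) ⇐ diol 15 + two molecules of silyl-protected 4-iodophenol 16 + 2 CO (double alkoxycarbonylation makes both 4-hydroxybenzoates at once).
2. 15 ⇐ diester 14 (i-Bu2AlH reduces both esters) ⇐ bromo ester 12 + methyl acrylate 13 (Heck reaction).
3. 12 (five-membered ring C with both stereocentres) ⇐ ring contraction of the six-membered (S)-flavanone silyl enol ether 11 by 1,2-shift of the ring A carbon from C4 to C3 ⇐ chromone 7 + aryl nucleophile from 8 (asymmetric 1,4-arylation sets C2).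
4. 7 and 8 both ⇐ 4-bromo-2-methoxyphenol 3 ⇐ guaiacol 2 ⇐ catechol 1; methyl propiolate 4 supplies the three pyranone carbons of 7.
5. Ring order: the pyranone ring is closed first (step 4) and is then contracted to the dihydrofuran ring (step 6); no other ring is built.

Assumption: tert-butyl(4-iodophenoxy)dimethylsilane 16 is purchased as the commercial silyl ether of 4-iodophenol.
Assumption: [RhCl((S)-binap)]2 delivers the aryl group to chromone 7 with the facial sense established for cyclic enones (giving 2S); the first run is checked by chiral HPLC and CD, and the (R) ligand is used if the sense is opposite.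

Ring labels: ring A = benzo ring of the benzofuran, ring B = pendant guaiacyl ring, ring C = oxygen heterocycle.

**Step 1**
Reactants: 1 catechol
Product: 2 2-methoxyphenol (guaiacol)
Conditions: MeI (1.0 equiv), K2CO3 (1.0 equiv), acetone, 56 °C
Reagents that add atoms: iodomethane CI
Why: Williamson mono-O-methylation; one equivalent of MeI with a weak base stops mainly at the mono-ether, and catechol and veratrole are removed by base extraction and distillation.

**Step 2**
Reactants: 2 2-methoxyphenol
Product: 3 4-bromo-2-methoxyphenol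
Conditions: NBS (1.0 equiv), MeCN, 0 → 20 °C
Reagents that add atoms: N-bromosuccinimide BrN1C(=O)CCC1=O
Why: Electrophilic aromatic bromination goes para to the free hydroxyl, the stronger director.

**Step 3**
Reactants: 3 4-bromo-2-methoxyphenol; 4 methyl propiolate
Product: 6 (E)-3-(4-bromo-2-methoxyphenoxy)prop-2-enoic acid, via methyl ester 5 (not isolated)
Conditions: DABCO (10 mol %), THF, 0 → 20 °C; then LiOH, H2O, 20 °C; then HCl to pH 2
Reagents that add atoms: lithium hydroxide [Li+].[OH-] (its oxygen becomes the carboxyl OH)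
Why: Amine-catalysed oxa-Michael addition of the phenol to the propiolate gives the E β-aryloxyacrylate, which is saponified in the same flask.

**Step 4**
Reactants: 6 (E)-3-(4-bromo-2-methoxyphenoxy)prop-2-enoic acid
Product: 7 6-bromo-8-methoxy-4H-chromen-4-one
Conditions: P2O5/MeSO3H (1:10 w/w), 70 °C
Reagents that add atoms: none
Why: Intramolecular Friedel–Crafts acylation at the only free position ortho to the ether oxygen closes the pyranone ring, the acid medium equilibrating the E/Z geometry so the acylium can reach the ring.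

**Step 5**
Reactants: 3 4-bromo-2-methoxyphenol
Product: 8 (4-bromo-2-methoxyphenoxy)tri(propan-2-yl)silane
Conditions: i-Pr3SiCl, imidazole, DMF, 20 °C
Reagents that add atoms: chlorotri(propan-2-yl)silane CC(C)[Si](Cl)(C(C)C)C(C)C
Why: Standard silylation of a phenol; the bulky aryl silyl ether tolerates the organometallic, oxidative, Heck and hydride steps and is removed by fluoride at the end.

**Step 6**
Reactants: 7 6-bromo-8-methoxy-4H-chromen-4-one; 8 (4-bromo-2-methoxyphenoxy)tri(propan-2-yl)silane
Product: 12 methyl (2S,3S)-5-bromo-7-methoxy-2-[3-methoxy-4-(triisopropylsilyloxy)phenyl]-2,3-dihydro-1-benzofuran-3-carboxylate, via arylmagnesium bromide 9 (not isolated), via arylzinc chloride 10 (not isolated), via silyl enol ether 11 (not isolated)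
Conditions: 8 (1.5 equiv), Mg, THF, 40 °C; ZnCl2, 0 °C; add to 7, [RhCl((S)-binap)]2 (3 mol %), Me3SiCl (1.5 equiv), THF, 20 °C; dilute with pentane, filter off Mg/Zn halides under Ar, concentrate; PhI(OH)OTs (1.3 equiv), HC(OMe)3/MeOH (3:1), −20 → 20 °C
Reagents that add atoms: methanol CO (ester OCH3 of 12); for the intermediates only: magnesium [Mg] (in 9), zinc chloride Cl[Zn]Cl (in 10), chlorotrimethylsilane C[Si](C)(C)Cl (in 11)
Why: Proposed new method: an asymmetric arylative ring contraction of a chromone, in which the (S)-BINAP complex of monovalent rhodium transfers the aryl group of 10 to one enantioface of C2 of 7 (as in the known rhodium-catalysed 1,4-addition of arylzinc chlorides to cyclic enones and 4-quinolones, Me3SiCl trapping the rhodium oxa-π-allyl as silyl enol ether 11 so that retro-oxa-Michael racemisation is shut off), after which the trivalent-iodine electrophile adds to C3 of the enol ether anti to the C2 aryl group, methanol adds to C4, and the ring A carbon C4a migrates from C4 to C3 antiperiplanar to the departing PhI (1,2-aryl shift, six- to five-membered ring) to give the 2,3-trans ester; the closest known reaction is the PhI(OAc)2- or Tl(NO3)3-mediated oxidative ring contraction of flavanone dimethyl ketals to trans-2-aryl-2,3-dihydrobenzofuran-3-carboxylates, here run for the first time on a silyl enol ether made in the same operation and without strong acid.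

**Step 7**
Reactants: 12 methyl (2S,3S)-5-bromo-7-methoxy-2-[3-methoxy-4-(triisopropylsilyloxy)phenyl]-2,3-dihydro-1-benzofuran-3-carboxylate; 13 methyl acrylate
Product: 14 methyl (2S,3S)-7-methoxy-5-[(E)-3-methoxy-3-oxoprop-1-enyl]-2-[3-methoxy-4-(triisopropylsilyloxy)phenyl]-2,3-dihydro-1-benzofuran-3-carboxylate
Conditions: Pd(OAc)2 (5 mol %), P(o-tol)3 (10 mol %), Et3N, MeCN, 85 °C
Reagents that add atoms: none
Why: Heck reaction: zerovalent palladium inserts into the aryl C–Br bond and syn-insertion/β-hydride elimination gives the E cinnamate; the trans ester is the thermodynamic isomer and ring opening from its enolate is stereoelectronically disfavoured, so the stereocentres hold under Et3N.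

**Step 8**
Reactants: 14 methyl (2S,3S)-7-methoxy-5-[(E)-3-methoxy-3-oxoprop-1-enyl]-2-[3-methoxy-4-(triisopropylsilyloxy)phenyl]-2,3-dihydro-1-benzofuran-3-carboxylate
Product: 15 (E)-3-[(2S,3R)-3-(hydroxymethyl)-7-methoxy-2-[3-methoxy-4-(triisopropylsilyloxy)phenyl]-2,3-dihydro-1-benzofuran-5-yl]prop-2-en-1-ol
Conditions: i-Bu2AlH (6 equiv), CH2Cl2, −78 → −20 °C; aq. KNaC4H4O6
Reagents that add atoms: none
Why: Hydride reduction of both esters (1,2-reduction of the enoate gives the allylic alcohol) under non-basic conditions leaves both stereocentres untouched; the C3 descriptor changes from S to R only because the priorities change.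

**Step 9**
Reactants: 15 (E)-3-[(2S,3R)-3-(hydroxymethyl)-7-methoxy-2-[3-methoxy-4-(triisopropylsilyloxy)phenyl]-2,3-dihydro-1-benzofuran-5-yl]prop-2-en-1-ol; 16 tert-butyl(4-iodophenoxy)dimethylsilane (2.5 equiv)
Product: 17 [(2S,3R)-5-[(E)-3-[4-(tert-butyldimethylsilyloxy)benzoyloxy]prop-1-enyl]-7-methoxy-2-[3-methoxy-4-(triisopropylsilyloxy)phenyl]-2,3-dihydro-1-benzofuran-3-yl]methyl 4-(tert-butyldimethylsilyloxy)benzoate
Conditions: Pd(OAc)2 (5 mol %), Xantphos (6 mol %), Et3N (4 equiv), CO (1 atm), toluene, 70 °C
Reagents that add atoms: carbon monoxide [C-]#[O+]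
Why: Palladium-catalysed alkoxycarbonylation (oxidative addition of the aryl iodide to zerovalent palladium, CO insertion, alcoholysis of the acylpalladium by each primary hydroxyl) forms both benzoates in one operation; all phenols are silylated, so only the two alcohols act as nucleophiles.

**Step 10**
Reactants: 17 the tris-silyl ether from step 9
Product: 18 quiquesetinerviusin A, [(2S,3R)-2-(4-hydroxy-3-methoxyphenyl)-5-[(E)-3-(4-hydroxybenzoyloxy)prop-1-enyl]-7-methoxy-2,3-dihydro-1-benzofuran-3-yl]methyl 4-hydroxybenzoate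
Conditions: Bu4NF (3.3 equiv), AcOH (3.5 equiv), THF, 0 °C
Reagents that add atoms: none
Why: Fluoride cleaves the three aryl Si–O bonds; the acetic acid buffer keeps the phenoxides protonated so the benzoate and cinnamyl esters and both stereocentres are not touched.

**Compound list**
1 | catechol (benzene-1,2-diol) | Oc1ccccc1O | starting material
2 | 2-methoxyphenol (guaiacol) | COc1ccccc1O | intermediate
3 | 4-bromo-2-methoxyphenol | COc1cc(Br)ccc1O | intermediate
4 | methyl propiolate | C#CC(=O)OC | starting material
5 | methyl (E)-3-(4-bromo-2-methoxyphenoxy)prop-2-enoate | COC(=O)/C=C/Oc1ccc(Br)cc1OC | intermediate (not isolated)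
6 | (E)-3-(4-bromo-2-methoxyphenoxy)prop-2-enoic acid | OC(=O)/C=C/Oc1ccc(Br)cc1OC | intermediate
7 | 6-bromo-8-methoxy-4H-chromen-4-one | O=c1ccoc2c(OC)cc(Br)cc12 | intermediate
8 | (4-bromo-2-methoxyphenoxy)tri(propan-2-yl)silane | COc1cc(Br)ccc1O[Si](C(C)C)(C(C)C)C(C)C | intermediate
9 | [3-methoxy-4-(triisopropylsilyloxy)phenyl]magnesium bromide | COc1cc([Mg]Br)ccc1O[Si](C(C)C)(C(C)C)C(C)C | intermediate (not isolated)
10 | [3-methoxy-4-(triisopropylsilyloxy)phenyl]zinc chloride | COc1cc([Zn]Cl)ccc1O[Si](C(C)C)(C(C)C)C(C)C | intermediate (not isolated)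
11 | (2S)-6-bromo-8-methoxy-2-[3-methoxy-4-(triisopropylsilyloxy)phenyl]-4-(trimethylsilyloxy)-2H-chromene | COc1cc([C@@H]2C=C(O[Si](C)(C)C)c3cc(Br)cc(OC)c3O2)ccc1O[Si](C(C)C)(C(C)C)C(C)C | intermediate (not isolated)
12 | methyl (2S,3S)-5-bromo-7-methoxy-2-[3-methoxy-4-(triisopropylsilyloxy)phenyl]-2,3-dihydro-1-benzofuran-3-carboxylate (2,3-trans) | COc1cc([C@H]2Oc3c(OC)cc(Br)cc3[C@@H]2C(=O)OC)ccc1O[Si](C(C)C)(C(C)C)C(C)C | intermediate
13 | methyl acrylate | C=CC(=O)OC | starting material
14 | methyl (2S,3S)-7-methoxy-5-[(E)-3-methoxy-3-oxoprop-1-enyl]-2-[3-methoxy-4-(triisopropylsilyloxy)phenyl]-2,3-dihydro-1-benzofuran-3-carboxylate | COc1cc([C@H]2Oc3c(OC)cc(/C=C/C(=O)OC)cc3[C@@H]2C(=O)OC)ccc1O[Si](C(C)C)(C(C)C)C(C)C | intermediate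
15 | (E)-3-[(2S,3R)-3-(hydroxymethyl)-7-methoxy-2-[3-methoxy-4-(triisopropylsilyloxy)phenyl]-2,3-dihydro-1-benzofuran-5-yl]prop-2-en-1-ol | COc1cc([C@H]2Oc3c(OC)cc(/C=C/CO)cc3[C@@H]2CO)ccc1O[Si](C(C)C)(C(C)C)C(C)C | intermediate
16 | tert-butyl(4-iodophenoxy)dimethylsilane | CC(C)(C)[Si](C)(C)Oc1ccc(I)cc1 | starting material
17 | [(2S,3R)-5-[(E)-3-[4-(tert-butyldimethylsilyloxy)benzoyloxy]prop-1-enyl]-7-methoxy-2-[3-methoxy-4-(triisopropylsilyloxy)phenyl]-2,3-dihydro-1-benzofuran-3-yl]methyl 4-(tert-butyldimethylsilyloxy)benzoate | COc1cc([C@H]2Oc3c(OC)cc(/C=C/COC(=O)c4ccc(O[Si](C)(C)C(C)(C)C)cc4)cc3[C@@H]2COC(=O)c2ccc(O[Si](C)(C)C(C)(C)C)cc2)ccc1O[Si](C(C)C)(C(C)C)C(C)C | intermediate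
18 | quiquesetinerviusin A, (2S,3R), 2,3-trans, E alkene | COc1cc([C@H]2Oc3c(OC)cc(/C=C/COC(=O)c4ccc(O)cc4)cc3[C@@H]2COC(=O)c2ccc(O)cc2)ccc1O | target

**Step count**
Total: 10 steps. Longest linear sequence: 9 steps (steps 1, 2, 3, 4, 6, 7, 8, 9, 10 from catechol); step 5 is the side branch from 3 to 8.

**Three steps most likely to fail**

Step 6 (the proposed new step). Three things can go wrong. The arylzinc may add to the vinylogous ester slowly or partly without the catalyst, which lowers the ee. The iodanyl intermediate may give 3-methoxylation, dehydrogenation to the flavone, or migration of ring B instead of ring A. Halide carried through the filtration would be oxidised by the iodine reagent and halogenate the enol ether. The fallback uses only known chemistry, sets out from 8 and 7 and comes back at 12. Compound 8 is lithiated (n-BuLi, THF, −78 °C), borylated with B(OiPr)3 and hydrolysed to [3-methoxy-4-(triisopropylsilyloxy)phenyl]boronic acid F1. F1 is added to chromone 7 under divalent-palladium/pyridine-oxazoline catalysis (Pd(OCOCF3)2, the enantiomer of t-BuPyOx that gives 2S, expected to be (R) from the cyclic enone model, NH4PF6, H2O, ClCH2CH2Cl, 60 °C). This gives the isolated (2S)-6-bromo-8-methoxy-2-[3-methoxy-4-(triisopropylsilyloxy)phenyl]-2,3-dihydro-4H-chromen-4-one F2, whose ee is measured. F2 is then ring-contracted under the established flavanone conditions (PhI(OAc)2, H2SO4, HC(OMe)3, 20 °C) to 12.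

Step 4. The ring is deactivated by bromine, and the acid-labile vinylogous ester can fragment back to phenol 3 before it acylates. The fallback builds the pyranone from an acetophenone instead; it sets out from 3 and comes back at 7. Compound 3 is acetylated (Ac2O, pyridine) to 4-bromo-2-methoxyphenyl acetate F3. Fries rearrangement (CF3SO3H, 60 °C; para position blocked) gives 1-(5-bromo-2-hydroxy-3-methoxyphenyl)ethanone F4. Condensation with Me2NCH(OMe)2 (toluene, 100 °C) gives (E)-1-(5-bromo-2-hydroxy-3-methoxyphenyl)-3-(dimethylamino)prop-2-en-1-one F5, and HCl in CH2Cl2 at 40 °C closes F5 to chromone 7.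

Step 9. Zerovalent palladium can ionise the newly formed electron-rich cinnamyl benzoate, and the second acylation may stall with the diol as limiting reagent. The fallback separates carboxylation from esterification; it sets out from 16 and 15 and comes back at 17. Compound 16 is converted by iodine–magnesium exchange (i-PrMgCl·LiCl, THF, −20 °C) and CO2 into 4-(tert-butyldimethylsilyloxy)benzoic acid F6. Diol 15 is then esterified with F6 (2.4 equiv) by the Steglich method (DCC, catalytic DMAP, CH2Cl2, 0 → 20 °C) to give 17.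

**Further compounds**
F1 | step 6 | [3-methoxy-4-(triisopropylsilyloxy)phenyl]boronic acid | COc1cc(B(O)O)ccc1O[Si](C(C)C)(C(C)C)C(C)C
F2 | step 6 | (2S)-6-bromo-8-methoxy-2-[3-methoxy-4-(triisopropylsilyloxy)phenyl]-2,3-dihydro-4H-chromen-4-one | COc1cc([C@@H]2CC(=O)c3cc(Br)cc(OC)c3O2)ccc1O[Si](C(C)C)(C(C)C)C(C)C
F3 | step 4 | 4-bromo-2-methoxyphenyl acetate | COc1cc(Br)ccc1OC(C)=O
F4 | step 4 | 1-(5-bromo-2-hydroxy-3-methoxyphenyl)ethanone | COc1cc(Br)cc(C(C)=O)c1O
F5 | step 4 | (E)-1-(5-bromo-2-hydroxy-3-methoxyphenyl)-3-(dimethylamino)prop-2-en-1-one | COc1cc(Br)cc(C(=O)/C=C/N(C)C)c1O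
F6 | step 9 | 4-(tert-butyldimethylsilyloxy)benzoic acid | CC(C)(C)[Si](C)(C)Oc1ccc(C(=O)O)cc1
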